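**Plan**
The target, 7-hydroxy-6-methoxy-3-(3,4,5-trimethoxyphenyl)chromen-4-one, has no stereocentre. The retrosynthesis first cuts the O7 protecting group and the O6–CH3 bond, then opens ring C at C4–C4a and at O1–C2.
Enabling feature: in ring A the oxygen O1 (on C8a) and the oxygen on C6 are para, so ring A is a hydroquinone. Its quinone can accept the acyl carbon C4 at C4a, and the ether oxygen on C7 stays distinct from the hydroxyl that appears on C6.
Forward, ring A: catechol monobenzyl ether is tert-butylated, debenzylated and oxidised to 2-tert-butoxy-1,4-benzoquinone. Ring B with C2–C3–C4: trimethoxyphenylacetic acid is converted into the arylmalonaldehyde and then its methyl enol ether.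
Ring C is then made in one flask: light-driven acyl transfer from the enal to the quinone (C4–C4a), then acid-promoted addition–elimination (O1–C2). Methylation of O6 and acidolysis of the tert-butyl ether finish the route.
Stereochemistry: nothing has to be set; the enol ether geometry is the only stereo-element on the way and it is erased when ring C closes.

Key step: step 6

Remark: the 7-oxygen is carried as a tert-butyl ether because an excited alkoxyquinone can abstract hydrogen from an O–CH2 group next to its carbonyl (a benzyl ether would be most exposed); benzyl serves only as a temporary mask so that one catechol oxygen can be tert-butylated.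
Remark: the methyl enol ether is drawn as the (E) isomer (methoxy anti to formyl), the geometry normally obtained on O-alkylation of such enolates; the (Z) isomer would serve equally.

Step 1
Reactants: 1 2-(benzyloxy)phenol
Product: 2 1-(benzyloxy)-2-(tert-butoxy)benzene
Conditions: isobutene (excess), TfOH (5 mol %), CH2Cl2, −78 °C; Et3N quench
Reagents that add atoms: isobutene (2-methylpropene), CC(C)=C
Why: Acid-catalysed addition of the phenol O–H across isobutene (tert-butyl ether formation via the tert-butyl cation) is standard for phenols; at −78 °C with catalytic acid O-alkylation should outrun Friedel–Crafts C-alkylation and the benzyl ether should be untouched.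

Step 2
Reactants: 2 1-(benzyloxy)-2-(tert-butoxy)benzene
Product: 3 2-(tert-butoxy)phenol
Conditions: H2 (1 atm), 10% Pd/C, EtOAc, rt
Reagents that add atoms: none
Why: Catalytic hydrogenolysis of the benzyl aryl ether frees the phenol, while an aryl tert-butyl ether is inert to these neutral conditions.

Step 3
Reactants: 3 2-(tert-butoxy)phenol
Product: 4 2-(tert-butoxy)cyclohexa-2,5-diene-1,4-dione (2-tert-butoxy-1,4-benzoquinone)
Conditions: (KSO3)2NO (2.5 equiv), KH2PO4 (aq.), acetone, 0 °C to rt, dark
Reagents that add atoms: potassium nitrosodisulfonate, [K+].[K+].[O]N(S(=O)(=O)[O-])S(=O)(=O)[O-]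
Why: Teuber oxidation: the phenoxyl radical is trapped by a second nitroxide at the free para carbon and loss of imidodisulfonate gives the para-quinone, as with other 2-alkoxyphenols; the buffered medium should spare the acid-labile vinylogous tert-butyl ester.

Step 4
Reactants: 5 2-(3,4,5-trimethoxyphenyl)acetic acid
Product: 8 (Z)-3-hydroxy-2-(3,4,5-trimethoxyphenyl)acrylaldehyde (chelated enol of the arylmalonaldehyde), via vinamidinium chloride 6 (not isolated), via aminoacrolein 7 (not isolated)
Conditions: POCl3 (3 equiv), DMF, 0 to 75 °C; ice, then NaOH (aq.), 90 °C; HCl (aq.) to pH 3, 0 °C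
Reagents that add atoms: N,N-dimethylformamide, CN(C)C=O; water (delivered as aqueous NaOH), O
Why: Vilsmeier–Haack–Arnold reaction: the chloroiminium reagent iminoalkylates the α-carbon twice with loss of CO2 to give the vinamidinium salt, and alkaline hydrolysis of both C–N bonds followed by acidification should deliver the arylmalonaldehyde as its enol.

Step 5
Reactants: 8 (Z)-3-hydroxy-2-(3,4,5-trimethoxyphenyl)acrylaldehyde
Product: 9 (E)-3-methoxy-2-(3,4,5-trimethoxyphenyl)acrylaldehyde
Conditions: Me2SO4 (1.1 equiv), K2CO3, acetone, rt
Reagents that add atoms: dimethyl sulfate, COS(=O)(=O)OC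
Why: O-Alkylation of a vinylogous carboxylic acid through its potassium enolate with a hard methylating agent; the aryl-bearing central carbon is hindered, so the enol ether (extended E geometry, as for β-methoxyacrylates) is expected.

Step 6
Reactants: 4 2-(tert-butoxy)cyclohexa-2,5-diene-1,4-dione and 9 (E)-3-methoxy-2-(3,4,5-trimethoxyphenyl)acrylaldehyde
Product: 11 7-(tert-butoxy)-6-hydroxy-3-(3,4,5-trimethoxyphenyl)-4H-chromen-4-one, via acylhydroquinone 10 (not isolated)
Conditions: 9 (3 equiv), PhH (degassed, Ar), blue LEDs (420–450 nm), rt; then AcOH, 50 °C, same flask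
Reagents that add atoms: none
Why: Proposed new method: visible light excites only quinone 4, whose n,π* triplet abstracts the formyl hydrogen of 9; the nucleophilic σ-acyl radical then bonds to quinone carbon C5 (the future C4a, by addition to a ground-state quinone or by recombination with the semiquinone), and hydrogen transfer with enolisation gives acylhydroquinone 10, so that two normally electrophilic carbons are joined as C4–C4a. The closest known reaction type is the photo-Friedel–Crafts acylation of 1,4-quinones by aldehydes to acylhydroquinones, which tolerates enals and methoxy-substituted aryl groups; untested are the pairing of an alkoxyquinone with a β-alkoxy enal and the ring closure in the same flask. Ring C then closes under acetic acid by a 6-endo-trig oxa-Michael addition of the hydroxyl ortho to the new ketone onto the β-methoxy enone followed by loss of methanol (O1–C2), the way 2-hydroxyaryl enaminones and β-alkoxy enones close to chromones; no stereocentre is formed and the enol ether geometry is erased. The step needs regioselectivity for C5 over C3 and C6, which the tert-butoxy group supplies: it makes C4=O a vinylogous ester carbonyl, so the nucleophilic radical adds β to the more electron-poor C1=O, at the carbon where nucleophiles add to 2-alkoxyquinones, while C3 is the donor-substituted and shielded carbon of the enol ether unit. It also needs hydrogen abstraction from the aldehyde to win over [2+2] addition and over intramolecular abstraction: the enol ether of 9 is a hindered push–pull (vinylogous formate) alkene and a poor partner for oxetane formation, only the quinone absorbs, 9 is used in excess, and the tert-butyl ether has no hydrogen on the carbon bound to oxygen, unlike a benzyl or methyl ether. Since only the hydroxyl next to the ketone can reach C2, 11 should emerge with O6 free and O7 masked, which settles the differentiation of the two ring A oxygens.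

Step 7
Reactants: 11 7-(tert-butoxy)-6-hydroxy-3-(3,4,5-trimethoxyphenyl)-4H-chromen-4-one
Product: 12 7-(tert-butoxy)-6-methoxy-3-(3,4,5-trimethoxyphenyl)-4H-chromen-4-one
Conditions: MeI (2 equiv), K2CO3, acetone, 50 °C
Reagents that add atoms: iodomethane, CI
Why: Williamson etherification of the only free phenol; the tert-butyl ether keeps O7 out of play, so the methyl group can only go to O6.

Step 8
Reactants: 12 7-(tert-butoxy)-6-methoxy-3-(3,4,5-trimethoxyphenyl)-4H-chromen-4-one
Product: 13 7-hydroxy-6-methoxy-3-(3,4,5-trimethoxyphenyl)-4H-chromen-4-one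
Conditions: CF3CO2H/CH2Cl2 (1:4), 0 °C to rt
Reagents that add atoms: none
Why: Acidolysis of the aryl tert-butyl ether (E1 loss of isobutene via the tert-butyl cation); aryl methyl ethers and the pyranone are stable to trifluoroacetic acid, so only the 7-hydroxyl should be unmasked.

**Compound list**
1 | 2-(benzyloxy)phenol | Oc1ccccc1OCc1ccccc1 | starting material
2 | 1-(benzyloxy)-2-(tert-butoxy)benzene | CC(C)(C)Oc1ccccc1OCc1ccccc1 | intermediate
3 | 2-(tert-butoxy)phenol | CC(C)(C)Oc1ccccc1O | intermediate
4 | 2-(tert-butoxy)cyclohexa-2,5-diene-1,4-dione | CC(C)(C)OC1=CC(=O)C=CC1=O | intermediate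
5 | 2-(3,4,5-trimethoxyphenyl)acetic acid | OC(=O)Cc1cc(OC)c(OC)c(OC)c1 | starting material
6 | [(E)-3-(dimethylamino)-2-(3,4,5-trimethoxyphenyl)prop-2-en-1-ylidene]dimethylammonium chloride (vinamidinium chloride) | CN(C)/C=C(/C=[N+](C)C)c1cc(OC)c(OC)c(OC)c1.[Cl-] | intermediate (not isolated)
7 | (E)-3-(dimethylamino)-2-(3,4,5-trimethoxyphenyl)acrylaldehyde (aminoacrolein) | CN(C)/C=C(/C=O)c1cc(OC)c(OC)c(OC)c1 | intermediate (not isolated)
8 | (Z)-3-hydroxy-2-(3,4,5-trimethoxyphenyl)acrylaldehyde, the chelated enol of 2-(3,4,5-trimethoxyphenyl)malonaldehyde | O/C=C(\C=O)c1cc(OC)c(OC)c(OC)c1 | intermediate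
9 | (E)-3-methoxy-2-(3,4,5-trimethoxyphenyl)acrylaldehyde | CO/C=C(/C=O)c1cc(OC)c(OC)c(OC)c1 | intermediate
10 | (E)-1-[4-(tert-butoxy)-2,5-dihydroxyphenyl]-3-methoxy-2-(3,4,5-trimethoxyphenyl)prop-2-en-1-one (acylhydroquinone; E drawn, photoisomerisation to an E/Z mixture is expected and harmless) | CO/C=C(/C(=O)c1cc(O)c(OC(C)(C)C)cc1O)c1cc(OC)c(OC)c(OC)c1 | intermediate (not isolated)
11 | 7-(tert-butoxy)-6-hydroxy-3-(3,4,5-trimethoxyphenyl)-4H-chromen-4-one | O=c1c(-c2cc(OC)c(OC)c(OC)c2)coc2cc(OC(C)(C)C)c(O)cc12 | intermediate
12 | 7-(tert-butoxy)-6-methoxy-3-(3,4,5-trimethoxyphenyl)-4H-chromen-4-one | O=c1c(-c2cc(OC)c(OC)c(OC)c2)coc2cc(OC(C)(C)C)c(OC)cc12 | intermediate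
13 | 7-hydroxy-6-methoxy-3-(3,4,5-trimethoxyphenyl)-4H-chromen-4-one | COc1cc2c(=O)c(-c3cc(OC)c(OC)c(OC)c3)coc2cc1O | target

**Step count**
Total: 8 steps. Longest linear sequence: 6 steps (steps 1, 2, 3, 6, 7, 8, from 2-(benzyloxy)phenol).

**Steps most likely to fail**

Step 6, the one new method of the route, comes first. The excited quinone may be quenched unproductively by electron transfer from the trimethoxyphenyl ring, it may add [2+2] across the enol ether instead of abstracting the formyl hydrogen, or the acyl group may be delivered to the wrong quinone carbon. The fallback is the classical polar isoflavone construction. It sets out from acid 5 and returns to the route at target 13. Friedel–Crafts acylation of purchased 4-methoxybenzene-1,3-diol with 5 in BF3·OEt2 at 85 °C should give the deoxybenzoin 1-(2,4-dihydroxy-5-methoxyphenyl)-2-(3,4,5-trimethoxyphenyl)ethan-1-one F1, acylated para to one hydroxyl and ortho to the other. Addition of DMF and MsCl to the same BF3·OEt2 solution at 70 °C formylates the methylene carbon to the enaminone (E)-3-(dimethylamino)-1-(2,4-dihydroxy-5-methoxyphenyl)-2-(3,4,5-trimethoxyphenyl)prop-2-en-1-one F2. F2 is not isolated and closes by addition–elimination with loss of dimethylamine to give 13 directly. Ring A then arrives with its methoxy group in place, so steps 1–3, 7 and 8 are not needed.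

Step 5. Methylation may occur on the central carbon instead of on oxygen, or the enol ether may be hydrolysed back to 8 during isolation. The fallback moves the bond formation from oxygen to carbon. It sets out from 8 and returns at 9. (COCl)2 with catalytic DMF in CH2Cl2 converts the enol into the vinylogous acid chloride 3-chloro-2-(3,4,5-trimethoxyphenyl)acrylaldehyde F3 (E/Z mixture). NaOMe in MeOH at 0 °C then replaces chloride by methoxide through addition–elimination, which can only give the O-methyl compound 9.

Step 4. Electrophilic formylation of the electron-rich trimethoxyphenyl nucleus may compete with iminoalkylation of the side chain, or the decarboxylative second formylation may stall. The fallback avoids chloroiminium chemistry and the malonaldehyde altogether. It sets out from 5 and returns at 9, bypassing 8 and step 5.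
- Fischer esterification (MeOH, H2SO4 cat.) gives methyl 2-(3,4,5-trimethoxyphenyl)acetate F4.
- Claisen formylation (HCO2Me, NaH, THF) gives methyl (Z)-3-hydroxy-2-(3,4,5-trimethoxyphenyl)acrylate F5.
- O-methylation (Me2SO4, K2CO3, DMF) gives methyl (E)-3-methoxy-2-(3,4,5-trimethoxyphenyl)acrylate F6.
- Reduction with i-Bu2AlH in CH2Cl2 at −78 °C gives (E)-3-methoxy-2-(3,4,5-trimethoxyphenyl)prop-2-en-1-ol F7.
- Oxidation of this allylic alcohol with MnO2 in CH2Cl2 gives 9.

Further compounds
F1 | step 6 | 1-(2,4-dihydroxy-5-methoxyphenyl)-2-(3,4,5-trimethoxyphenyl)ethan-1-one | COc1cc(C(=O)Cc2cc(OC)c(OC)c(OC)c2)c(O)cc1O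
F2 | step 6 | (E)-3-(dimethylamino)-1-(2,4-dihydroxy-5-methoxyphenyl)-2-(3,4,5-trimethoxyphenyl)prop-2-en-1-one | COc1cc(C(=O)/C(=C/N(C)C)c2cc(OC)c(OC)c(OC)c2)c(O)cc1O
F3 | step 5 | 3-chloro-2-(3,4,5-trimethoxyphenyl)acrylaldehyde (E/Z mixture) | O=CC(=CCl)c1cc(OC)c(OC)c(OC)c1
F4 | step 4 | methyl 2-(3,4,5-trimethoxyphenyl)acetate | COC(=O)Cc1cc(OC)c(OC)c(OC)c1
F5 | step 4 | methyl (Z)-3-hydroxy-2-(3,4,5-trimethoxyphenyl)acrylate | O/C=C(\C(=O)OC)c1cc(OC)c(OC)c(OC)c1
F6 | step 4 | methyl (E)-3-methoxy-2-(3,4,5-trimethoxyphenyl)acrylate | CO/C=C(/C(=O)OC)c1cc(OC)c(OC)c(OC)c1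
F7 | step 4 | (E)-3-methoxy-2-(3,4,5-trimethoxyphenyl)prop-2-en-1-ol | CO/C=C(/CO)c1cc(OC)c(OC)c(OC)c1
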